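## The problem

Compound 19 is a 1,2-dioxolane (ring atoms O1–O2–C3–C4–C5) in which both oxygen-bearing carbons are quaternary. C3 carries a methyl group and the CH2CO2H arm (C2, C1). C5 carries a methyl group and the chain C6–C17, which holds the C7 methyl branch and two E-alkenes (C12=C13 and the styrenyl C16=C17) and ends in a phenyl group. There are three stereocentres, C3 (R), C5 (R) and C7 (R), and the two ring methyl groups are cis. Neither ring centre bears hydrogen, so nothing can be corrected by epimerisation. C7 is one methylene away from C5 on a freely rotating chain and cannot be expected to direct C5, so C7 must come from the chiral pool and the ring centres must be set, or sorted, when the ring is made. Once the ring exists, the O–O bond excludes catalytic hydrogenation, dissolving metals, hydride reagents and low-valent metals, and the β-peroxy ester can open through its enolate, so later steps must be oxidative, neutral or only weakly basic. The two alkenes are π-nucleophiles that would not survive a cationic, ozonolytic or hydrogenation step, so they have to arrive after the ring. A short synthesis is possible because the ring maps onto two simple pieces: C5 with its methyl group and C6 is a methyl ketone in latent form (as a peroxycarbenium ion that already carries O1 and O2), and C4–C3 with the C3 methyl group and the acetate arm is the skeleton of a 3-methylbut-3-enoate whose CH2 terminus is C4.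

## Retrosynthesis

**Acid to ester.** Target 19 is traced back to its methyl ester 18, a change of functional group only. The ester keeps the carboxyl group silent towards the Lewis acid of the ring construction and the base of the olefination. The forward step must be a hydrolysis that leaves the O–O bond and the configuration of C3 alone.

**C12=C13.** In 18 the C12=C13 double bond is cut, giving aldehyde 14 and tetrazolyl sulfone 17. A cut at C16=C17 or in the C14–C15 bond would leave an alkene in the piece that has to pass through the cationic ring construction. The cut at C12=C13 removes both alkenes and the phenyl group at once, and 17 already carries the styrene in its final E form. The forward reaction must give an E-alkene without any reducing agent, which excludes the reductive sulfone olefination and points to the one-pot Julia–Kocienski variant.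

**C12 oxidation level.** Aldehyde 14 goes back through alcohol 13 to benzoate 12. A benzoate is chosen for the C12 oxygen because it resists SnCl4, peroxide and hydrogenation catalysts and comes in with the commercial alkene 4. Its methanolysis leaves the methyl ester of the acetate arm unchanged, since that exchange is degenerate.

**The ring.** In 12 the bonds C4–C5 and O2–C3 are cut, giving the silylperoxy ketal 8 and the commercial alkene 9.
- The mirror-image cut (C3–C4 and O1–C5) would make the chain the alkene and would deliver the acetate arm two oxidation levels too low.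
- Building the O–O unit stepwise by peroxide alkylations at two tertiary carbons is not realistic.
- The chosen cut removes the ring, both quaternary centres and two skeletal bonds in one operation, and divides 12 into a five-carbon ester and one chiral chain.
- The forward reaction needs the alkene to attack through its CH2 carbon and the resulting cation to be closed by the peroxide oxygen faster than it loses a proton.
- No stereocontrol can be asked of this step, so 12 must be separable from its diastereomers.

**Peroxy ketal.** Ketal 8 goes back by O–Si cleavage to the α-methoxy hydroperoxide 7, and this by removal of the OOH and OCH3 groups to keto benzoate 6. The precursor has no peroxide and one stereocentre.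

**Chain.** Keto benzoate 6 is the hydrogenation product of enone benzoate 5, which is cut at C10=C11 into ketone 3 and allyl benzoate 4. The isopropylidene end of the citronellal skeleton is thereby exchanged for the two carbons C11 and C12 with their oxygen. Ozonolysis to the C10 aldehyde followed by a two-carbon homologation, reduction and protection would need more steps and a differentiation from the ketone. The forward cross-metathesis only has to make a trisubstituted alkene react; its geometry is irrelevant.

**Methyl ketone.** Ketone 3 goes back through alcohol 2 to (R)-citronellal 1 by cutting the C5–CH3 bond. C7 is bought, not made.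

**Sulfone.** Sulfone 17 comes from sulfide 16 by oxidation, and 16 from the commercial alcohol 15 by C–S bond formation. Neither step touches the styrene.

## Roads not taken

Alternative 1: The cut removes both arms from a ready-made dioxolane, at C3–C2 and C5–C6. In the forward key step Me3SiOSO2CF3 would ionise the two ketal carbons of 3,5-dimethoxy-3,5-dimethyl-1,2-dioxolane A1 in turn. The two nucleophilic termini of the 2-silyloxyallylsilane A2 would add to them and close a six-membered carbocycle, giving the bridged meso ketone A3.
- Merits: the bridge forces the two methyl groups cis, and a single desymmetrising oxidation of the meso ketone could in principle fix both ring centres absolutely, with no diastereomer separation.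
- Weak points: after oxidative opening of the bridge, C3 has its acetate arm but C5 carries only C6 as a hydroxymethyl group. The whole chain must then be attached at this neopentyl-type carbon and C7 created next to it with the O–O bond present, without hydrogenation or hydride reagents. The double ionisation and the desymmetrisation of a peroxide-bridged ketone have no close model, and the route is much longer.
- Comparison: this road is clearly better in ring stereocontrol; the chosen plan loses a large part of its annulation product to diastereomers. Against that it sets six ordinary steps to the annulation substrate, C7 from the chiral pool and a convergent chain assembly.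

Alternative 2: The cut is at both C–O bonds (O1–C5 and O2–C3), the two oxygens coming from O2 gas and the ring carbons from a cyclopropane. In the forward key step a phenylselenyl radical from (C6H5Se)2 and light adds to the vinyl group of vinylcyclopropane A4. The C3–C5 bond opens to a tertiary C5 radical, O2 is captured, and the peroxyl radical closes 5-exo onto C3 with loss of the selenyl radical, giving the vinyl dioxolane A5.
- Merits: neutral conditions, no Lewis acid, selenium in catalytic amount, and a radical closure that may favour the cis arrangement more than a cationic one does.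
- Weak points: A4, with two adjacent quaternary ring carbons, is not available in a few steps, and its stereocentres are erased in the ring opening, so C5 is again unrelated to C7. The vinyl group must then be turned into CH2CO2H by anti-Markovnikov hydration and two oxidations, the first of which brings a borane to the O–O bond. Selenyl and peroxyl radicals would attack the styrene, so the chain must still be completed late.
- Comparison: equal in the C5/C7 problem and possibly better in cis preference, but longer on both sides of the key step. The chosen plan sets a commercial alkene at the correct oxidation level against it.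

Alternative 3: The cut is the mirror image of the chosen one, at C3–C4 and O1–C5. In the forward key step SnCl4 would ionise the silylperoxy ketal A6, derived from a silyl-protected four-carbon hydroxy ketone. The CH2 terminus of the chain alkene A7 would add to it, and the tertiary cation at C5 would be trapped by the peroxide oxygen to give A8.
- Merits: A7 is a plain 2-methylalk-1-ene without an electron-withdrawing ester near the reacting carbon, so it is a better nucleophile than 9 and less prone to proton loss after addition. A6 comes from a cheap achiral ketone.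
- Weak points: the arm arrives protected and two oxidation levels low, so desilylation and oxidation to the acid follow the ring closure. The β-silyloxy group of the peroxycarbenium ion can be lost by elimination, A7 costs an extra methylenation from ketone 6, and the stereochemical outcome is no better because C7 is still remote.
- Comparison: in the annulation itself this road is probably the more reliable. The chosen plan sets against it an acetate arm at the right oxidation level from a commercial alkene and an endgame about three steps shorter; the separation burden is the same.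

Key step: step 7

Assumption: (R)-citronellal 1 is taken in high enantiomeric purity; C7 is never touched, so the enantiomeric purity of 19 equals that of 1.

## Route

Step 1
Reactants: 1 (R)-citronellal
Product: 2 (4R)-4,8-dimethylnon-7-en-2-ol (both C2 epimers)
Conditions: CH3MgBr (1.2 equiv), Et2O, −78 → 0 °C; aq NH4Cl
Reagents that add atoms: methylmagnesium bromide, C[Mg]Br
Why: Grignard addition to an unhindered aldehyde at low temperature, where addition outruns the Lewis acid-promoted carbonyl-ene cyclisation of citronellal. The new carbinol centre is formed without control and is removed in step 2; C7 is not touched.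

Step 2
Reactants: 2 (4R)-4,8-dimethylnon-7-en-2-ol
Product: 3 (4R)-4,8-dimethylnon-7-en-2-one
Conditions: Dess–Martin periodinane (1.2 equiv), CH2Cl2, 0 °C → rt
Reagents that add atoms: none
Why: Dess–Martin oxidation of a secondary alcohol to the methyl ketone. The trisubstituted alkene is inert and the stereocentre is β to the carbonyl, so enolisation cannot erode it.

Step 3
Reactants: 3 (4R)-4,8-dimethylnon-7-en-2-one; 4 allyl benzoate
Product: 5 (2E,6R)-6-methyl-8-oxonon-2-en-1-yl benzoate (E major; the Z isomer is carried along)
Conditions: 4 (3 equiv), second-generation Grubbs catalyst RuCl2(=CHPh)(H2IMes)(PCy3) (5 mol%), CH2Cl2, 40 °C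
Reagents that add atoms: none
Why: Olefin cross-metathesis: the ruthenium alkylidene formed from excess 4 exchanges the isopropylidene terminus of 3 for the CH–CH2OBz unit, and 2-methylpropene leaves as a gas, as known for prenyl-type alkenes with N-heterocyclic carbene ruthenium catalysts. The alkene geometry does not matter because step 4 saturates it.

Step 4
Reactants: 5 (2E,6R)-6-methyl-8-oxonon-2-en-1-yl benzoate
Product: 6 (6R)-6-methyl-8-oxononyl benzoate
Conditions: H2 (1 atm), 5% Rh/Al2O3, EtOAc, rt
Reagents that add atoms: none
Why: Heterogeneous alkene hydrogenation. Rh/Al2O3 is preferred to Pd/C because it saturates allylic esters with little C–O hydrogenolysis, and it leaves the ketone and the benzoate alone.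

Step 5
Reactants: 6 (6R)-6-methyl-8-oxononyl benzoate
Product: 7 (6R)-8-hydroperoxy-8-methoxy-6-methylnonyl benzoate (both C8 epimers)
Conditions: 30% aq H2O2 (4 equiv), iodine (10 mol%), CH3OH, rt
Reagents that add atoms: hydrogen peroxide, OO; methanol, CO
Why: Iodine-catalysed perketalisation of a ketone: in methanol, H2O2 and CH3OH add to the carbonyl carbon through the oxocarbenium ion to give the α-methoxy hydroperoxide, the known outcome of this reagent system in methanol. The new C8 centre is formed as both epimers, which is immaterial because it becomes planar in step 7.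

Step 6
Reactants: 7 (6R)-8-hydroperoxy-8-methoxy-6-methylnonyl benzoate
Product: 8 (6R)-8-methoxy-6-methyl-8-[(triethylsilyl)peroxy]nonyl benzoate (both C8 epimers)
Conditions: Et3SiCl (1.3 equiv), imidazole (2 equiv), DMF, 0 °C
Reagents that add atoms: chlorotriethylsilane, CC[Si](Cl)(CC)CC
Why: O-Silylation of a hydroperoxide with a silyl chloride and imidazole, the standard access to triethylsilylperoxy ketals. The ketal and the benzoate are stable to the weakly basic medium.

Step 7
Reactants: 8 (6R)-8-methoxy-6-methyl-8-[(triethylsilyl)peroxy]nonyl benzoate; 9 methyl 3-methylbut-3-enoate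
Product: 12 methyl 2-[(3R,5R)-5-[(2R)-7-(benzoyloxy)-2-methylheptyl]-3,5-dimethyl-1,2-dioxolan-3-yl]acetate, via peroxycarbenium ion 10 (not isolated), via tertiary carbenium ion 11 (not isolated)
Conditions: 9 (3 equiv), SnCl4 (1.5 equiv), CH2Cl2, −78 °C; aq NaHCO3; SiO2 chromatography, then preparative HPLC
Reagents that add atoms: none
Why: SnCl4 abstracts methoxide from ketal 8 to give the triethylsilylperoxycarbenium ion 10. The CH2 terminus of the 1,1-disubstituted alkene 9 adds to the cationic carbon (C4–C5), which places the charge on the tertiary carbon C3 of 11 and so fixes the regiochemistry. The silylated distal peroxide oxygen then donates a lone pair to C3 (O2–C3) and silicon leaves with the methoxide as CH3OSiEt3, so that SnCl4 is formally returned; this is a five-membered closure by cation capture in which the acceptor is a vacant p orbital, so no Baldwin-type trajectory limit applies. The closest known reaction type is the SnCl4-mediated [3+2] annulation of triethylsilylperoxy ketals with 1,1-disubstituted alkenes to 3,3,5,5-tetrasubstituted 1,2-dioxolanes. C5 is configured in the C–C bond formation, where only the remote C7 centre distinguishes the two faces of the planar ion 10, so no useful bias is expected. C3 is configured in the ring closure, where CH3 and CH2CO2CH3 differ too little in size to give more than a weak preference for the cis-dimethyl arrangement. The step therefore needs regio- and chemoselectivity, not stereoselectivity: the first is secured by the 1,1-disubstitution of 9, the second by a chain that carries no alkene and by excess 9 at −78 °C, so that capture of 10 and closure of 11 outrun proton loss. The (3R,5R) isomer 12 is to be separated from its three diastereomers, the cis from the trans pairs on silica gel and the two cis isomers by HPLC with the benzoate as chromophore.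

Step 8
Reactants: 12 methyl 2-[(3R,5R)-5-[(2R)-7-(benzoyloxy)-2-methylheptyl]-3,5-dimethyl-1,2-dioxolan-3-yl]acetate
Product: 13 methyl 2-[(3R,5R)-5-[(2R)-7-hydroxy-2-methylheptyl]-3,5-dimethyl-1,2-dioxolan-3-yl]acetate
Conditions: K2CO3 (0.3 equiv), CH3OH, 0 °C → rt
Reagents that add atoms: none
Why: Base-catalysed transesterification of the benzoate with methanol; the methyl ester only exchanges with its own alcohol. The ring carbons bear no hydrogen, so Kornblum–DeLaMare cleavage is impossible, and the low temperature and substoichiometric carbonate keep ester enolisation (the entry to retro-oxa-Michael opening at C3) slow.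

Step 9
Reactants: 13 methyl 2-[(3R,5R)-5-[(2R)-7-hydroxy-2-methylheptyl]-3,5-dimethyl-1,2-dioxolan-3-yl]acetate
Product: 14 methyl 2-[(3R,5R)-3,5-dimethyl-5-[(2R)-2-methyl-7-oxoheptyl]-1,2-dioxolan-3-yl]acetate
Conditions: Dess–Martin periodinane (1.3 equiv), CH2Cl2, 0 °C → rt
Reagents that add atoms: none
Why: Dess–Martin oxidation of a primary alcohol to the aldehyde under neutral, non-reducing conditions that leave the dialkyl peroxide and the ester alone.

Step 10
Reactants: 15 (4E)-5-phenylpent-4-en-1-ol
Product: 16 1-phenyl-5-{[(4E)-5-phenylpent-4-en-1-yl]sulfanyl}-1H-tetrazole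
Conditions: 1-phenyl-1H-tetrazole-5-thiol (1.2 equiv), PPh3 (1.2 equiv), DIAD (1.2 equiv), THF, 0 °C → rt
Reagents that add atoms: 1-phenyl-1H-tetrazole-5-thiol, Sc1nnnn1-c1ccccc1
Why: Mitsunobu thioetherification of a primary alcohol with an acidic heteroaryl thiol. No stereocentre is involved and the styrene is inert.

Step 11
Reactants: 16 1-phenyl-5-{[(4E)-5-phenylpent-4-en-1-yl]sulfanyl}-1H-tetrazole
Product: 17 1-phenyl-5-{[(4E)-5-phenylpent-4-en-1-yl]sulfonyl}-1H-tetrazole
Conditions: 30% aq H2O2 (excess), (NH4)6Mo7O24·4H2O (10 mol%), EtOH, 0 °C → rt
Reagents that add atoms: hydrogen peroxide, OO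
Why: Molybdate-catalysed oxidation of the sulfide to the sulfone with H2O2. This system is chosen over a peracid because it does not epoxidise the styrenyl double bond.

Step 12
Reactants: 14 methyl 2-[(3R,5R)-3,5-dimethyl-5-[(2R)-2-methyl-7-oxoheptyl]-1,2-dioxolan-3-yl]acetate; 17 1-phenyl-5-{[(4E)-5-phenylpent-4-en-1-yl]sulfonyl}-1H-tetrazole
Product: 18 methyl 2-[(3R,5R)-3,5-dimethyl-5-[(2R,7E,11E)-2-methyl-12-phenyldodeca-7,11-dien-1-yl]-1,2-dioxolan-3-yl]acetate
Conditions: 17 (1.3 equiv), KN(SiMe3)2 (1.25 equiv), DME, −60 °C; then 14, −60 °C → rt; aq NH4Cl
Reagents that add atoms: none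
Why: Julia–Kocienski olefination: the potassium salt of 17 adds to aldehyde 14, and Smiles rearrangement with loss of SO2 and the tetrazolate gives the C12=C13 alkene; 1-phenyltetrazolyl sulfones with a potassium counter-ion in DME favour the E-alkene with unbranched partners. The sulfonyl carbanion is formed before 14 is added and is much less basic than the amide base, which protects the ester and the ring; the C16=C17 geometry is carried in unchanged.

Step 13
Reactants: 18 methyl 2-[(3R,5R)-3,5-dimethyl-5-[(2R,7E,11E)-2-methyl-12-phenyldodeca-7,11-dien-1-yl]-1,2-dioxolan-3-yl]acetate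
Product: 19 2-[(3R,5R)-3,5-dimethyl-5-[(2R,7E,11E)-2-methyl-12-phenyldodeca-7,11-dien-1-yl]-1,2-dioxolan-3-yl]acetic acid
Conditions: LiOH·H2O (3 equiv), THF/H2O (3:1), 0 °C → rt; 1 M HCl to pH 3
Reagents that add atoms: lithium hydroxide, [Li+].[OH-]
Why: Saponification of a methyl ester with LiOH. The carboxylate formed shuts off further enolisation, the fully substituted peroxide carbons cannot fragment under base, and the two alkenes are unaffected.

## Compound list

1 | (R)-citronellal, (3R)-3,7-dimethyloct-6-enal | C[C@H](CCC=C(C)C)CC=O | starting material
2 | (4R)-4,8-dimethylnon-7-en-2-ol (both C2 epimers) | C[C@H](CCC=C(C)C)CC(C)O | intermediate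
3 | (4R)-4,8-dimethylnon-7-en-2-one | C[C@H](CCC=C(C)C)CC(C)=O | intermediate
4 | allyl benzoate (prop-2-en-1-yl benzoate) | C=CCOC(=O)c1ccccc1 | starting material
5 | (2E,6R)-6-methyl-8-oxonon-2-en-1-yl benzoate (E major; Z isomer carried along) | C[C@H](CC/C=C/COC(=O)c1ccccc1)CC(C)=O | intermediate
6 | (6R)-6-methyl-8-oxononyl benzoate | C[C@H](CCCCCOC(=O)c1ccccc1)CC(C)=O | intermediate
7 | (6R)-8-hydroperoxy-8-methoxy-6-methylnonyl benzoate (both C8 epimers) | C[C@H](CCCCCOC(=O)c1ccccc1)CC(C)(OC)OO | intermediate
8 | (6R)-8-methoxy-6-methyl-8-[(triethylsilyl)peroxy]nonyl benzoate (both C8 epimers) | C[C@H](CCCCCOC(=O)c1ccccc1)CC(C)(OC)OO[Si](CC)(CC)CC | intermediate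
9 | methyl 3-methylbut-3-enoate | C=C(C)CC(=O)OC | starting material
10 | [(4R)-9-(benzoyloxy)-4-methylnonan-2-ylidene][(triethylsilyl)oxy]oxonium (peroxycarbenium ion, not isolated) | C[C@H](CCCCCOC(=O)c1ccccc1)CC(C)=[O+]O[Si](CC)(CC)CC | intermediate
11 | 3-ylium cation of methyl (7R)-12-(benzoyloxy)-3,5,7-trimethyl-5-[(triethylsilyl)peroxy]dodecanoate (tertiary carbenium ion, both C5 epimers, not isolated) | C[C@H](CCCCCOC(=O)c1ccccc1)CC(C)(OO[Si](CC)(CC)CC)C[C+](C)CC(=O)OC | intermediate
12 | methyl 2-[(3R,5R)-5-[(2R)-7-(benzoyloxy)-2-methylheptyl]-3,5-dimethyl-1,2-dioxolan-3-yl]acetate | C[C@H](CCCCCOC(=O)c1ccccc1)C[C@]1(C)C[C@](C)(CC(=O)OC)OO1 | intermediate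
13 | methyl 2-[(3R,5R)-5-[(2R)-7-hydroxy-2-methylheptyl]-3,5-dimethyl-1,2-dioxolan-3-yl]acetate | C[C@H](CCCCCO)C[C@]1(C)C[C@](C)(CC(=O)OC)OO1 | intermediate
14 | methyl 2-[(3R,5R)-3,5-dimethyl-5-[(2R)-2-methyl-7-oxoheptyl]-1,2-dioxolan-3-yl]acetate | C[C@H](CCCCC=O)C[C@]1(C)C[C@](C)(CC(=O)OC)OO1 | intermediate
15 | (4E)-5-phenylpent-4-en-1-ol | OCCC/C=C/c1ccccc1 | starting material
16 | 1-phenyl-5-{[(4E)-5-phenylpent-4-en-1-yl]sulfanyl}-1H-tetrazole | C(CC/C=C/c1ccccc1)Sc1nnnn1-c1ccccc1 | intermediate
17 | 1-phenyl-5-{[(4E)-5-phenylpent-4-en-1-yl]sulfonyl}-1H-tetrazole | O=S(=O)(CCC/C=C/c1ccccc1)c1nnnn1-c1ccccc1 | intermediate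
18 | methyl 2-[(3R,5R)-3,5-dimethyl-5-[(2R,7E,11E)-2-methyl-12-phenyldodeca-7,11-dien-1-yl]-1,2-dioxolan-3-yl]acetate | C[C@H](CCCC/C=C/CC/C=C/c1ccccc1)C[C@]1(C)C[C@](C)(CC(=O)OC)OO1 | intermediate
19 | 2-[(3R,5R)-3,5-dimethyl-5-[(2R,7E,11E)-2-methyl-12-phenyldodeca-7,11-dien-1-yl]-1,2-dioxolan-3-yl]acetic acid | C[C@H](CCCC/C=C/CC/C=C/c1ccccc1)C[C@]1(C)C[C@](C)(CC(=O)O)OO1 | target

## Step count and least certain steps

Total: 13 steps. Longest linear sequence: 11 steps (steps 1–9, 12 and 13, from 1). The sulfone branch (steps 10 and 11) joins at step 12.

**Step 7 (key step).** Two things are most likely to go wrong.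
- Face selection at C5 is expected to be essentially absent and the cis/trans preference at C3 weak. Much of the material therefore ends in diastereomers, and the separation of the two cis-dimethyl isomers, which differ only in the C5/C7 relationship, rests on HPLC. If they do not separate at 12, the separation can be repeated at 13 or 14.
- The tertiary cation sits next to an ester-activated CH2 and may lose a proton in competition with ring closure. Addition may also be slow because the ester lowers the nucleophilicity of the alkene and binds SnCl4.

Fallback, from 8 back to 12: ketal 8 would be combined under the same SnCl4 conditions with the more electron-rich alkene triisopropyl[(3-methylbut-3-en-1-yl)oxy]silane F1, made from commercial 3-methylbut-3-en-1-ol with (i-Pr)3SiCl and imidazole. After the same separation this should give (3S,5R)-5-[(2R)-7-(benzoyloxy)-2-methylheptyl]-3,5-dimethyl-3-{2-[(triisopropylsilyl)oxy]ethyl}-1,2-dioxolane F2. Bu4NF buffered with acetic acid in THF would free (6R)-7-[(3R,5S)-5-(2-hydroxyethyl)-3,5-dimethyl-1,2-dioxolan-3-yl]-6-methylheptyl benzoate F3. Catalytic TEMPO with PhI(OAc)2 in aqueous acetonitrile would oxidise it to 2-[(3R,5R)-5-[(2R)-7-(benzoyloxy)-2-methylheptyl]-3,5-dimethyl-1,2-dioxolan-3-yl]acetic acid F4, and (CH3)3SiCHN2 in methanol/toluene would give 12.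

**Step 5.** The perketalisation is an equilibrium. With an acyclic methyl ketone it may stop short, run on to the geminal dihydroperoxide, or revert to the ketone during chromatography.

Fallback, from 6 back to 7: Wittig methylenation of 6 (Ph3PCH3Br, KOC(CH3)3, THF, 0 °C) would give (6R)-6,8-dimethylnon-8-en-1-yl benzoate F5 (the same compound as A7). Ozonolysis of F5 in CH3OH/CH2Cl2 at −78 °C cleaves the 1,1-disubstituted alkene to the more substituted carbonyl oxide, which methanol traps as the α-methoxy hydroperoxide 7.

**Step 12.** E-selectivity may be insufficient, since both partners are unbranched, and the base may partly enolise the β-peroxy ester, opening the ring at C3. Residual Z isomer would have to be removed on AgNO3-impregnated silica.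

Fallback, from 13 (with 15) back to 18: the roles of the partners are exchanged and phosphines are avoided in the presence of the peroxide.
- Alcohol 13 would be converted with CH3SO2Cl and Et3N into methyl 2-[(3R,5R)-5-[(2R)-7-(methanesulfonyloxy)-2-methylheptyl]-3,5-dimethyl-1,2-dioxolan-3-yl]acetate F6.
- Displacement with 1-phenyl-1H-tetrazole-5-thiol and K2CO3 in acetone would give methyl 2-[(3R,5R)-3,5-dimethyl-5-[(2R)-2-methyl-7-[(1-phenyl-1H-tetrazol-5-yl)sulfanyl]heptyl]-1,2-dioxolan-3-yl]acetate F7.
- Oxidation with H2O2 and (NH4)6Mo7O24·4H2O would give methyl 2-[(3R,5R)-3,5-dimethyl-5-[(2R)-2-methyl-7-[(1-phenyl-1H-tetrazol-5-yl)sulfonyl]heptyl]-1,2-dioxolan-3-yl]acetate F8.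
- Alcohol 15 would be oxidised with Dess–Martin periodinane to (4E)-5-phenylpent-4-enal F9.
- KN(SiMe3)2 would be added to a mixture of F8 and F9 in DME at −60 °C, so that the sulfonyl carbanion is trapped as it forms, to give 18.

**Step 13.** Hydroxide may induce retro-oxa-Michael opening, with loss of configuration at C3, in competition with a slow hydrolysis of the ester next to a quaternary carbon.

Fallback, from 18 directly to 19: enzymatic hydrolysis with pig liver esterase in pH 7 phosphate buffer with acetone as co-solvent at rt, which avoids free hydroxide; no new compound is made.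

## Further compounds

F1 | step 7 | triisopropyl[(3-methylbut-3-en-1-yl)oxy]silane | C=C(C)CCO[Si](C(C)C)(C(C)C)C(C)C
F2 | step 7 | (3S,5R)-5-[(2R)-7-(benzoyloxy)-2-methylheptyl]-3,5-dimethyl-3-{2-[(triisopropylsilyl)oxy]ethyl}-1,2-dioxolane | C[C@H](CCCCCOC(=O)c1ccccc1)C[C@]1(C)C[C@](C)(CCO[Si](C(C)C)(C(C)C)C(C)C)OO1
F3 | step 7 | (6R)-7-[(3R,5S)-5-(2-hydroxyethyl)-3,5-dimethyl-1,2-dioxolan-3-yl]-6-methylheptyl benzoate | C[C@H](CCCCCOC(=O)c1ccccc1)C[C@]1(C)C[C@](C)(CCO)OO1
F4 | step 7 | 2-[(3R,5R)-5-[(2R)-7-(benzoyloxy)-2-methylheptyl]-3,5-dimethyl-1,2-dioxolan-3-yl]acetic acid | C[C@H](CCCCCOC(=O)c1ccccc1)C[C@]1(C)C[C@](C)(CC(=O)O)OO1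
F5 | step 5 | (6R)-6,8-dimethylnon-8-en-1-yl benzoate | C[C@H](CCCCCOC(=O)c1ccccc1)CC(C)=C
F6 | step 12 | methyl 2-[(3R,5R)-5-[(2R)-7-(methanesulfonyloxy)-2-methylheptyl]-3,5-dimethyl-1,2-dioxolan-3-yl]acetate | C[C@H](CCCCCOS(C)(=O)=O)C[C@]1(C)C[C@](C)(CC(=O)OC)OO1
F7 | step 12 | methyl 2-[(3R,5R)-3,5-dimethyl-5-[(2R)-2-methyl-7-[(1-phenyl-1H-tetrazol-5-yl)sulfanyl]heptyl]-1,2-dioxolan-3-yl]acetate | C[C@H](CCCCCSc1nnnn1-c1ccccc1)C[C@]2(C)C[C@](C)(CC(=O)OC)OO2
F8 | step 12 | methyl 2-[(3R,5R)-3,5-dimethyl-5-[(2R)-2-methyl-7-[(1-phenyl-1H-tetrazol-5-yl)sulfonyl]heptyl]-1,2-dioxolan-3-yl]acetate | C[C@H](CCCCCS(=O)(=O)c1nnnn1-c1ccccc1)C[C@]2(C)C[C@](C)(CC(=O)OC)OO2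
F9 | step 12 | (4E)-5-phenylpent-4-enal | O=CCC/C=C/c1ccccc1
F0 | step 13 | none | none
A1 | alternative 1 | 3,5-dimethoxy-3,5-dimethyl-1,2-dioxolane (cis and trans) | COC1(C)CC(C)(OC)OO1
A2 | alternative 1 | trimethyl{[3-(trimethylsilyl)prop-1-en-2-yl]oxy}silane | C=C(C[Si](C)(C)C)O[Si](C)(C)C
A3 | alternative 1 | (1R,5S)-1,5-dimethyl-6,7-dioxabicyclo[3.2.1]octan-3-one (meso) | O=C1C[C@]2(C)C[C@](C)(C1)OO2
A4 | alternative 2 | tert-butyl{[(6R)-7-(2-ethenyl-1,2-dimethylcyclopropyl)-6-methylheptyl]oxy}diphenylsilane (cyclopropane stereoisomers) | C[C@H](CCCCCO[Si](c1ccccc1)(c2ccccc2)C(C)(C)C)CC3(C)CC3(C)C=C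
A5 | alternative 2 | (3R,5R)-3-ethenyl-3,5-dimethyl-5-[(2R)-7-(tert-butyldiphenylsilyloxy)-2-methylheptyl]-1,2-dioxolane | C[C@H](CCCCCO[Si](c1ccccc1)(c2ccccc2)C(C)(C)C)C[C@]3(C)C[C@](C)(C=C)OO3
A6 | alternative 3 | tert-butyl{3-methoxy-3-[(triethylsilyl)peroxy]butoxy}diphenylsilane | CC(OC)(CCO[Si](c1ccccc1)(c2ccccc2)C(C)(C)C)OO[Si](CC)(CC)CC
A7 | alternative 3 | (6R)-6,8-dimethylnon-8-en-1-yl benzoate | C[C@H](CCCCCOC(=O)c1ccccc1)CC(C)=C
A8 | alternative 3 | (3S,5R)-3-[2-(tert-butyldiphenylsilyloxy)ethyl]-5-[(2R)-7-(benzoyloxy)-2-methylheptyl]-3,5-dimethyl-1,2-dioxolane | C[C@H](CCCCCOC(=O)c1ccccc1)C[C@]1(C)C[C@](C)(CCO[Si](c2ccccc2)(c3ccccc3)C(C)(C)C)OO1
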